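## Retrosynthetic overview

1. Germacrane numbering is used: lactone C12(=O)–C11(=C13)–C7–C8–O; carbocycle C8–C9–C10(C14H2OAc)=C1–C2–C3–C4(C15H2OAc)=C5–C6(OH)–C7. The target comes from a triol by acylation of the two primary allylic hydroxyls, C13 from Mannich methylenation of the lactone, and C14–OH from reduction of a C14 enal.
2. Key disconnection: the C3–C4 bond of the ten-membered ring, formed in a five-to-ten ring expansion. An N-alkoxyphthalimide of a 2-substituted cyclopent-2-en-1-ol (ring C14–C10=C1–C2–C3, tied through C9 to C8) and a (Z)-alkenyl iodide at C4 are joined at nickel after alkoxy-radical β-scission of the C14–C3 ring bond.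
3. Enabling feature: the five-carbon arc C14–C10(=C1)–C2–C3 of the ten-membered ring is a cyclopentenol cut open at C14–C3. The cut makes C14 the oxygenated one-carbon branch, frees C3 as a primary radical for bonding to C4, and hands the ring-enforced cis relation of C14 and C2 to the C1=C10 alkene (C9 trans to C2).
4. Precursor: trans-γ-lactone with C7 and C8 from an Evans syn-aldol/lactonisation of a succinate imide with a cyclopentenylacetaldehyde; C6 from Noyori transfer hydrogenation of a C6 ynone; the C4 iodide and the C4=C5 geometry from trans-hydrosilylation/iododesilylation.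
5. Ring order: cyclopentene (bought as its bromo ketal), then the γ-lactone (step 4), then the ten-membered carbocycle (step 14), in which the five-membered carbocycle is consumed.

Key step: step 14

Remark on the chemistry: compounds 21–23 are carried as both epimers at the cyclopentenyl carbinol carbon (C14); this centre becomes the sp2 formyl carbon in step 14, so both epimers converge. Compounds 1, 2, 6, 7 and 13 are taken to be catalogue materials.

## Route

Step 1
Reactants: 1 6-bromo-1,4-dioxaspiro[4.4]non-6-ene; 2 oxirane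
Product: 4 2-(1,4-dioxaspiro[4.4]non-6-en-6-yl)ethan-1-ol, via alkenyllithium 3 (not isolated)
Conditions: n-BuLi, THF, −78 °C; 2, −78 → 0 °C; H2O
Reagents that add atoms: none
Why: Bromine–lithium exchange gives the α-keto vinyl anion equivalent, which opens the epoxide at carbon (alkenyllithium epoxide opening) and so attaches the future C9–C8 unit to C10.

Step 2
Reactants: 4 2-(1,4-dioxaspiro[4.4]non-6-en-6-yl)ethan-1-ol
Product: 5 2-(1,4-dioxaspiro[4.4]non-6-en-6-yl)acetaldehyde
Conditions: Dess–Martin periodinane, NaHCO3, CH2Cl2, 0 °C → rt; used at once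
Reagents that add atoms: none
Why: Dess–Martin oxidation under buffered, non-basic conditions should give the β,γ-unsaturated aldehyde without loss of the ketal or migration of the ring alkene into conjugation.

Step 3
Reactants: 6 (R)-4-benzyloxazolidin-2-one; 7 methyl 4-chloro-4-oxobutanoate
Product: 8 methyl 4-[(4R)-4-benzyl-2-oxooxazolidin-3-yl]-4-oxobutanoate
Conditions: n-BuLi, THF, −78 °C; 7, −78 → 0 °C
Reagents that add atoms: none
Why: N-acylation of the lithiated Evans auxiliary by the acid chloride is a standard acyl substitution and leaves the methyl ester untouched.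

Step 4
Reactants: 8 methyl 4-[(4R)-4-benzyl-2-oxooxazolidin-3-yl]-4-oxobutanoate; 5 2-(1,4-dioxaspiro[4.4]non-6-en-6-yl)acetaldehyde
Product: 10 (4R)-4-benzyl-3-{[(2S,3R)-2-(1,4-dioxaspiro[4.4]non-6-en-6-ylmethyl)-5-oxooxolan-3-yl]carbonyl}oxazolidin-2-one, via syn-aldol adduct 9 (not isolated)
Conditions: Bu2BOTf, i-Pr2NEt, CH2Cl2, −78 → 0 °C; 5, −78 → 0 °C; pH 7 buffer, MeOH, H2O2, 0 °C; lactonisation on work-up (silica gel, CH2Cl2)
Reagents that add atoms: none
Why: Evans syn-aldol reaction through the Z-boron enolate of the imide and a Zimmerman–Traxler chair, in which the (R)-benzyl auxiliary sets C7 and C8 syn with the required absolute sense, after which the C8 hydroxyl closes onto the methyl ester to give the trans-γ-lactone and so fixes the lactone at O8.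

Step 5
Reactants: 10 trans-lactone imide
Product: 12 (2S,3R)-2-(1,4-dioxaspiro[4.4]non-6-en-6-ylmethyl)-5-oxooxolane-3-carboxylic acid, via lithium peroxycarboxylate 11 (not isolated)
Conditions: LiOH·H2O, 30% H2O2, THF/H2O, 0 °C; Na2SO3 (aq); dilute HCl to pH 4, 0 °C
Reagents that add atoms: hydrogen peroxide, OO
Why: Hydroperoxide-mediated cleavage of the Evans imide attacks the exocyclic carbonyl selectively, the peracid is reduced by sulfite, and any opened lactone should re-close on mild acidification while the ketal survives at pH 4.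

Step 6
Reactants: 12 lactone acid; 13 tert-butyldimethyl(prop-2-yn-1-yloxy)silane
Product: 15 (4R,5S)-4-[4-(tert-butyldimethylsilyloxy)but-2-ynoyl]-5-(1,4-dioxaspiro[4.4]non-6-en-6-ylmethyl)oxolan-2-one, via acyl chloride 14 (not isolated)
Conditions: 1-chloro-N,N,2-trimethylprop-1-en-1-amine, CH2Cl2, 0 °C; then 13, PdCl2(PPh3)2 (2 mol%), CuI (4 mol%), Et3N (1.1 equiv), THF, rt
Reagents that add atoms: none
Why: Neutral acid-chloride formation followed by acyl Sonogashira coupling should give the ynone with only brief exposure of the base-sensitive β-acyloxy ketone to amine.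

Step 7
Reactants: 15 ynone
Product: 16 (4S,5S)-4-[(1S)-4-(tert-butyldimethylsilyloxy)-1-hydroxybut-2-yn-1-yl]-5-(1,4-dioxaspiro[4.4]non-6-en-6-ylmethyl)oxolan-2-one
Conditions: Ru[(S,S)-TsNCH(Ph)CH(Ph)NH](η6-p-cymene) (2 mol%), i-PrOH, rt
Reagents that add atoms: none
Why: Noyori asymmetric transfer hydrogenation of an alkynyl ketone, in which the (S,S)-catalyst recognises the alkyne as the π-group and should set C6 under catalyst control (S descriptor here, the spatial arrangement of 6R in the target).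

Step 8
Reactants: 16 propargylic alcohol
Product: 17 (4S,5S)-4-[(1S,2Z)-4-(tert-butyldimethylsilyloxy)-1-hydroxy-3-(triethylsilyl)but-2-en-1-yl]-5-(1,4-dioxaspiro[4.4]non-6-en-6-ylmethyl)oxolan-2-one
Conditions: [Cp*Ru(MeCN)3]PF6 (5 mol%), Et3SiH, CH2Cl2, 0 °C → rt
Reagents that add atoms: triethylsilane, CC[SiH](CC)CC
Why: Ruthenium-catalysed trans-hydrosilylation of a propargylic alcohol should place silicon on the alkyne carbon distal to the free hydroxyl (C4) and hydrogen on C5 from the opposite side, which sets the C4=C5 geometry with silicon cis to C6.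

Step 9
Reactants: 17 vinylsilane
Product: 18 (4S,5S)-4-[(1S,2Z)-4-(tert-butyldimethylsilyloxy)-1-hydroxy-3-iodobut-2-en-1-yl]-5-(1,4-dioxaspiro[4.4]non-6-en-6-ylmethyl)oxolan-2-one
Conditions: N-iodosuccinimide, 2,6-lutidine, (CF3)2CHOH, 0 °C
Reagents that add atoms: N-iodosuccinimide, O=C1CCC(=O)N1I
Why: Iododesilylation by ipso attack of iodonium on the vinylsilane (β-silyl cation) should replace silicon by iodine with retention, giving the iodide cis to C6.

Step 10
Reactants: 18 iodo alcohol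
Product: 19 (4R,5S)-4-[(1S,2Z)-1,4-bis(tert-butyldimethylsilyloxy)-3-iodobut-2-en-1-yl]-5-(1,4-dioxaspiro[4.4]non-6-en-6-ylmethyl)oxolan-2-one
Conditions: TBSOTf, 2,6-lutidine, CH2Cl2, −78 °C
Reagents that add atoms: tert-butyldimethylsilyl triflate, CC(C)(C)[Si](C)(C)OS(=O)(=O)C(F)(F)F
Why: Silyl ether formation masks the C6 hydroxyl for the Mitsunobu step and for the later enolate chemistry.

Step 11
Reactants: 19 bis-silyl ether ketal
Product: 20 (4R,5S)-4-[(1S,2Z)-1,4-bis(tert-butyldimethylsilyloxy)-3-iodobut-2-en-1-yl]-5-[(5-oxocyclopent-1-en-1-yl)methyl]oxolan-2-one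
Conditions: pyridinium p-toluenesulfonate (cat.), THF/H2O, rt
Reagents that add atoms: water, O
Why: Acid-catalysed hydrolysis of the allylic (enone) ketal is far faster than cleavage of the silyl ethers and should unmask the cyclopentenone selectively.

Step 12
Reactants: 20 cyclopentenone
Product: 21 (4R,5S)-4-[(1S,2Z)-1,4-bis(tert-butyldimethylsilyloxy)-3-iodobut-2-en-1-yl]-5-[(5-hydroxycyclopent-1-en-1-yl)methyl]oxolan-2-one (both carbinol epimers)
Conditions: NaBH4, CeCl3·7H2O, MeOH, −40 °C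
Reagents that add atoms: none
Why: Luche reduction should give 1,2-reduction of the enone without touching the lactone or the alkenyl iodide, and the new carbinol centre need not be controlled because it is destroyed in step 14.

Step 13
Reactants: 21 cyclopentenol
Product: 22 2-{[2-({(2S,3R)-3-[(1S,2Z)-1,4-bis(tert-butyldimethylsilyloxy)-3-iodobut-2-en-1-yl]-5-oxooxolan-2-yl}methyl)cyclopent-2-en-1-yl]oxy}isoindoline-1,3-dione (both epimers)
Conditions: N-hydroxyphthalimide, PPh3, diisopropyl azodicarboxylate, THF, 0 °C → rt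
Reagents that add atoms: N-hydroxyphthalimide, O=C1c2ccccc2C(=O)N1O
Why: Mitsunobu reaction with the acidic N-hydroxyphthalimide should form the O–N bond by SN2 at C14 and so install a reductively triggered alkoxy-radical precursor.

Step 14
Reactants: 22 N-alkoxyphthalimide
Product: 25 (3aR,4R,5E,9Z,11aS)-4-(tert-butyldimethylsilyloxy)-6-[(tert-butyldimethylsilyloxy)methyl]-2-oxo-2,3,3a,4,7,8,11,11a-octahydrocyclodeca[b]furan-10-carbaldehyde, via cyclopentenyloxyl radical 23 (not isolated), via ring-opened C3 radical 24 (not isolated)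
Conditions: NiBr2(dme) (30 mol%), 4,4′-di-tert-butyl-2,2′-bipyridine (36 mol%), 4CzIPN (3 mol%), Hantzsch ester (1.5 equiv), 2,6-lutidine (2 equiv), DMA, blue LEDs, rt; 22 added by syringe pump, final about 1 mM
Reagents that add atoms: none
Why: Proposed new method: single-electron reduction of the N-alkoxyphthalimide (photoexcited 4CzIPN with Hantzsch ester) cleaves the N–O bond to the cyclopentenyloxyl radical 23, whose β-scission breaks the C14–C3 ring bond (the only β-bond to an sp3 carbon, with gain of enal conjugation) and gives the primary C3 radical 24; zerovalent nickel inserts into the C4–I bond, the alkenylnickel species captures the radical, and reductive elimination from trivalent nickel forms the C3–C4 bond. The closest known reaction type is the nickel/photoredox C(sp3)–C(sp2) coupling of aryl halides with carbon radicals released by β-scission of alkoxy radicals from N-alkoxyphthalimides of cycloalkanols; new here are the macrocyclising intramolecular mode, the alkenyl iodide partner and the allylic alkoxy radical. The ten-membered carbocycle closes through an eleven-membered nickelacycle (radical capture at nickel, then C–C reductive elimination), the net result being a five-to-ten ring expansion. No stereocentre is created: C6, C7 and C8 are untouched, the C1=C10 geometry (C14 cis to C2) is inherited from the five-membered ring and the C4=C5 geometry from the stereoretentive coupling of the (Z)-iodide. The step needs β-scission to outrun 1,5-hydrogen abstraction by the alkoxy radical, and intramolecular capture at nickel to outrun hydrogen transfer to C3 and intermolecular coupling; the first should be secured by the allylic, conjugation-forming fragmentation, the second by high dilution, slow addition and a high nickel loading.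

Step 15
Reactants: 25 macrocyclic enal
Product: 26 (3aR,4R,5E,9Z,11aS)-4-(tert-butyldimethylsilyloxy)-6-[(tert-butyldimethylsilyloxy)methyl]-10-(hydroxymethyl)-3a,4,7,8,11,11a-hexahydrocyclodeca[b]furan-2(3H)-one
Conditions: NaBH4, CeCl3·7H2O, MeOH, −40 °C
Reagents that add atoms: none
Why: Luche reduction should reduce the enal 1,2 to the primary allylic alcohol (C14–OH) and leave the lactone intact.

Step 16
Reactants: 26 macrocyclic allylic alcohol
Product: 27 (3aR,4R,5E,9Z,11aS)-4-(tert-butyldimethylsilyloxy)-6,10-bis[(tert-butyldimethylsilyloxy)methyl]-3a,4,7,8,11,11a-hexahydrocyclodeca[b]furan-2(3H)-one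
Conditions: TBSCl, imidazole, DMF, rt
Reagents that add atoms: tert-butyldimethylsilyl chloride, CC(C)(C)[Si](C)(C)Cl
Why: Silylation of the primary hydroxyl removes the only acidic proton besides the lactone α-hydrogens before enolate formation.

Step 17
Reactants: 27 tris-silyl lactone
Product: 30 (3aR,4R,5E,9Z,11aS)-4-(tert-butyldimethylsilyloxy)-6,10-bis[(tert-butyldimethylsilyloxy)methyl]-3-methylidene-3a,4,7,8,11,11a-hexahydrocyclodeca[b]furan-2(3H)-one, via Mannich base 28 (not isolated), via trimethylammonium iodide 29 (not isolated)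
Conditions: lithium diisopropylamide, THF, −78 °C; CH2=NMe2+ I−, −78 °C → rt; MeI, MeOH, rt; NaHCO3 (aq), CH2Cl2, rt
Reagents that add atoms: N,N-dimethylmethyleneiminium iodide (Eschenmoser's salt), C=[N+](C)C.[I-]
Why: Deprotonation at C11, Mannich alkylation with Eschenmoser's salt, N-methylation and E1cB (Hofmann-type) elimination should give the α-methylene lactone, the transient C11 centre being destroyed.

Step 18
Reactants: 30 α-methylene tris-silyl lactone
Product: 31 (3aS,4R,5E,9Z,11aS)-4-hydroxy-6,10-bis(hydroxymethyl)-3-methylidene-3a,4,7,8,11,11a-hexahydrocyclodeca[b]furan-2(3H)-one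
Conditions: HF·pyridine, pyridine, THF, 0 °C → rt
Reagents that add atoms: none
Why: Fluoride-mediated cleavage of the three silyl ethers under buffered acidic conditions should spare the α-methylene lactone and the 1,5-diene.

Step 19
Reactants: 31 triol
Product: 32 [(3aS,4R,5E,9Z,11aS)-4-hydroxy-3-methylidene-2-oxo-2,3,3a,4,7,8,11,11a-octahydrocyclodeca[b]furan-6,10-diyl]bis(methylene) diacetate (target)
Conditions: AcCl (2.2 equiv), 2,4,6-collidine, CH2Cl2, −78 °C
Reagents that add atoms: acetyl chloride, CC(Cl)=O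
Why: Kinetically selective acylation of the two unhindered primary allylic hydroxyls over the hindered secondary C6 hydroxyl (acyl chloride with collidine at low temperature) should give the diacetate.

## Compound list

1 | 6-bromo-1,4-dioxaspiro[4.4]non-6-ene | BrC1=CCCC12OCCO2 | starting material
2 | oxirane | C1CO1 | starting material
3 | (1,4-dioxaspiro[4.4]non-6-en-6-yl)lithium | [Li]C1=CCCC12OCCO2 | intermediate
4 | 2-(1,4-dioxaspiro[4.4]non-6-en-6-yl)ethan-1-ol | OCCC1=CCCC12OCCO2 | intermediate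
5 | 2-(1,4-dioxaspiro[4.4]non-6-en-6-yl)acetaldehyde | O=CCC1=CCCC12OCCO2 | intermediate
6 | (R)-4-benzyloxazolidin-2-one | O=C1N[C@H](Cc2ccccc2)CO1 | starting material
7 | methyl 4-chloro-4-oxobutanoate | COC(=O)CCC(Cl)=O | starting material
8 | methyl 4-[(4R)-4-benzyl-2-oxooxazolidin-3-yl]-4-oxobutanoate | COC(=O)CCC(=O)N1[C@H](Cc2ccccc2)COC1=O | intermediate
9 | methyl (3R,4S)-3-{[(4R)-4-benzyl-2-oxooxazolidin-3-yl]carbonyl}-5-(1,4-dioxaspiro[4.4]non-6-en-6-yl)-4-hydroxypentanoate (syn-aldol adduct) | COC(=O)C[C@@H](C(=O)N1[C@H](Cc2ccccc2)COC1=O)[C@@H](O)CC1=CCCC12OCCO2 | intermediate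
10 | (4R)-4-benzyl-3-{[(2S,3R)-2-(1,4-dioxaspiro[4.4]non-6-en-6-ylmethyl)-5-oxooxolan-3-yl]carbonyl}oxazolidin-2-one | O=C1C[C@@H](C(=O)N2[C@H](Cc3ccccc3)COC2=O)[C@H](CC2=CCCC23OCCO3)O1 | intermediate
11 | (2S,3R)-2-(1,4-dioxaspiro[4.4]non-6-en-6-ylmethyl)-5-oxooxolane-3-carboperoxoic acid (present as its lithium salt) | O=C1C[C@@H](C(=O)OO)[C@H](CC2=CCCC23OCCO3)O1 | intermediate
12 | (2S,3R)-2-(1,4-dioxaspiro[4.4]non-6-en-6-ylmethyl)-5-oxooxolane-3-carboxylic acid | O=C1C[C@@H](C(=O)O)[C@H](CC2=CCCC23OCCO3)O1 | intermediate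
13 | tert-butyldimethyl(prop-2-yn-1-yloxy)silane | C#CCO[Si](C)(C)C(C)(C)C | starting material
14 | (2S,3R)-2-(1,4-dioxaspiro[4.4]non-6-en-6-ylmethyl)-5-oxooxolane-3-carbonyl chloride | O=C1C[C@@H](C(Cl)=O)[C@H](CC2=CCCC23OCCO3)O1 | intermediate
15 | (4R,5S)-4-[4-(tert-butyldimethylsilyloxy)but-2-ynoyl]-5-(1,4-dioxaspiro[4.4]non-6-en-6-ylmethyl)oxolan-2-one | O=C1C[C@@H](C(=O)C#CCO[Si](C)(C)C(C)(C)C)[C@H](CC2=CCCC23OCCO3)O1 | intermediate
16 | (4S,5S)-4-[(1S)-4-(tert-butyldimethylsilyloxy)-1-hydroxybut-2-yn-1-yl]-5-(1,4-dioxaspiro[4.4]non-6-en-6-ylmethyl)oxolan-2-one | O=C1C[C@@H]([C@H](O)C#CCO[Si](C)(C)C(C)(C)C)[C@H](CC2=CCCC23OCCO3)O1 | intermediate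
17 | (4S,5S)-4-[(1S,2Z)-4-(tert-butyldimethylsilyloxy)-1-hydroxy-3-(triethylsilyl)but-2-en-1-yl]-5-(1,4-dioxaspiro[4.4]non-6-en-6-ylmethyl)oxolan-2-one | O=C1C[C@@H]([C@H](O)/C=C(\[Si](CC)(CC)CC)CO[Si](C)(C)C(C)(C)C)[C@H](CC2=CCCC23OCCO3)O1 | intermediate
18 | (4S,5S)-4-[(1S,2Z)-4-(tert-butyldimethylsilyloxy)-1-hydroxy-3-iodobut-2-en-1-yl]-5-(1,4-dioxaspiro[4.4]non-6-en-6-ylmethyl)oxolan-2-one | O=C1C[C@@H]([C@H](O)/C=C(\I)CO[Si](C)(C)C(C)(C)C)[C@H](CC2=CCCC23OCCO3)O1 | intermediate
19 | (4R,5S)-4-[(1S,2Z)-1,4-bis(tert-butyldimethylsilyloxy)-3-iodobut-2-en-1-yl]-5-(1,4-dioxaspiro[4.4]non-6-en-6-ylmethyl)oxolan-2-one | O=C1C[C@@H]([C@H](O[Si](C)(C)C(C)(C)C)/C=C(\I)CO[Si](C)(C)C(C)(C)C)[C@H](CC2=CCCC23OCCO3)O1 | intermediate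
20 | (4R,5S)-4-[(1S,2Z)-1,4-bis(tert-butyldimethylsilyloxy)-3-iodobut-2-en-1-yl]-5-[(5-oxocyclopent-1-en-1-yl)methyl]oxolan-2-one | O=C1C[C@@H]([C@H](O[Si](C)(C)C(C)(C)C)/C=C(\I)CO[Si](C)(C)C(C)(C)C)[C@H](CC2=CCCC2=O)O1 | intermediate
21 | (4R,5S)-4-[(1S,2Z)-1,4-bis(tert-butyldimethylsilyloxy)-3-iodobut-2-en-1-yl]-5-[(5-hydroxycyclopent-1-en-1-yl)methyl]oxolan-2-one (both carbinol epimers) | O=C1C[C@@H]([C@H](O[Si](C)(C)C(C)(C)C)/C=C(\I)CO[Si](C)(C)C(C)(C)C)[C@H](CC2=CCCC2O)O1 | intermediate
22 | 2-{[2-({(2S,3R)-3-[(1S,2Z)-1,4-bis(tert-butyldimethylsilyloxy)-3-iodobut-2-en-1-yl]-5-oxooxolan-2-yl}methyl)cyclopent-2-en-1-yl]oxy}isoindoline-1,3-dione (both epimers) | O=C1C[C@@H]([C@H](O[Si](C)(C)C(C)(C)C)/C=C(\I)CO[Si](C)(C)C(C)(C)C)[C@H](CC2=CCCC2ON2C(=O)c3ccccc3C2=O)O1 | intermediate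
23 | cyclopent-2-en-1-yloxyl radical from 22 (N–O bond cleaved) | O=C1C[C@@H]([C@H](O[Si](C)(C)C(C)(C)C)/C=C(\I)CO[Si](C)(C)C(C)(C)C)[C@H](CC2=CCCC2[O])O1 | intermediate
24 | (3Z)-4-formyl-5-{(2S,3R)-3-[(1S,2Z)-1,4-bis(tert-butyldimethylsilyloxy)-3-iodobut-2-en-1-yl]-5-oxooxolan-2-yl}pent-3-en-1-yl radical | O=C1C[C@@H]([C@H](O[Si](C)(C)C(C)(C)C)/C=C(\I)CO[Si](C)(C)C(C)(C)C)[C@H](C/C(C=O)=C/C[CH2])O1 | intermediate
25 | (3aR,4R,5E,9Z,11aS)-4-(tert-butyldimethylsilyloxy)-6-[(tert-butyldimethylsilyloxy)methyl]-2-oxo-2,3,3a,4,7,8,11,11a-octahydrocyclodeca[b]furan-10-carbaldehyde | C1C(=O)O[C@H]2C/C(C=O)=C/CC/C(CO[Si](C)(C)C(C)(C)C)=C\[C@@H](O[Si](C)(C)C(C)(C)C)[C@H]12 | intermediate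
26 | (3aR,4R,5E,9Z,11aS)-4-(tert-butyldimethylsilyloxy)-6-[(tert-butyldimethylsilyloxy)methyl]-10-(hydroxymethyl)-3a,4,7,8,11,11a-hexahydrocyclodeca[b]furan-2(3H)-one | C1C(=O)O[C@H]2C/C(CO)=C/CC/C(CO[Si](C)(C)C(C)(C)C)=C\[C@@H](O[Si](C)(C)C(C)(C)C)[C@H]12 | intermediate
27 | (3aR,4R,5E,9Z,11aS)-4-(tert-butyldimethylsilyloxy)-6,10-bis[(tert-butyldimethylsilyloxy)methyl]-3a,4,7,8,11,11a-hexahydrocyclodeca[b]furan-2(3H)-one | C1C(=O)O[C@H]2C/C(CO[Si](C)(C)C(C)(C)C)=C/CC/C(CO[Si](C)(C)C(C)(C)C)=C\[C@@H](O[Si](C)(C)C(C)(C)C)[C@H]12 | intermediate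
28 | 3-[(dimethylamino)methyl] derivative of 27 (Mannich base; C3 of the lactone not defined) | CN(C)CC1C(=O)O[C@H]2C/C(CO[Si](C)(C)C(C)(C)C)=C/CC/C(CO[Si](C)(C)C(C)(C)C)=C\[C@@H](O[Si](C)(C)C(C)(C)C)[C@H]12 | intermediate
29 | trimethylammonium iodide of 28 | C[N+](C)(C)CC1C(=O)O[C@H]2C/C(CO[Si](C)(C)C(C)(C)C)=C/CC/C(CO[Si](C)(C)C(C)(C)C)=C\[C@@H](O[Si](C)(C)C(C)(C)C)[C@H]12.[I-] | intermediate
30 | (3aR,4R,5E,9Z,11aS)-4-(tert-butyldimethylsilyloxy)-6,10-bis[(tert-butyldimethylsilyloxy)methyl]-3-methylidene-3a,4,7,8,11,11a-hexahydrocyclodeca[b]furan-2(3H)-one | C=C1C(=O)O[C@H]2C/C(CO[Si](C)(C)C(C)(C)C)=C/CC/C(CO[Si](C)(C)C(C)(C)C)=C\[C@@H](O[Si](C)(C)C(C)(C)C)[C@H]12 | intermediate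
31 | (3aS,4R,5E,9Z,11aS)-4-hydroxy-6,10-bis(hydroxymethyl)-3-methylidene-3a,4,7,8,11,11a-hexahydrocyclodeca[b]furan-2(3H)-one | C=C1C(=O)O[C@H]2C/C(CO)=C/CC/C(CO)=C\[C@@H](O)[C@H]12 | intermediate
32 | [(3aS,4R,5E,9Z,11aS)-4-hydroxy-3-methylidene-2-oxo-2,3,3a,4,7,8,11,11a-octahydrocyclodeca[b]furan-6,10-diyl]bis(methylene) diacetate | C=C1C(=O)O[C@H]2C/C(COC(C)=O)=C/CC/C(COC(C)=O)=C\[C@@H](O)[C@H]12 | target

## Count and risks

Total step count: 19. Longest linear sequence: 18 steps (steps 1, 2 and 4–19 from compound 1; step 3 is a one-step side branch).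

Steps most likely to fail:

1. Step 14 (Proposed new method). What may go wrong:
   - the C3 radical may be quenched before it reaches nickel, by hydrogen transfer from the newly formed formyl group (a six-membered transition state is available because C14 is cis to C2) or from the Hantzsch ester;
   - the alkoxy radical may abstract the C8 hydrogen instead of fragmenting;
   - zerovalent nickel may ionise the allylic C–O bond;
   - capture may become intermolecular, leading to oligomers.

   Fallback with known chemistry, from 21 and back at 27: the free cyclopentenol 21 is fragmented under hypoiodite conditions (PhI(OAc)2, I2, visible light, cyclohexane/CH2Cl2), where iodine traps the C3 radical at a diffusion-controlled rate, to give the (Z)-iodo enal F1. Luche reduction gives the iodo allylic alcohol F2, and silylation (TBSCl, imidazole) gives the silyl ether F3. An intramolecular nickel-catalysed reductive alkyl–alkenyl cross-electrophile coupling (NiBr2(dme), 4,4′-di-tert-butyl-2,2′-bipyridine, Mn, NaI, DMA, high dilution) then closes the C3–C4 bond and gives 27 directly, with no formyl hydrogen present at the radical stage.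

2. Step 8. What may go wrong: loss of regiocontrol in the hydrosilylation, because two propargylic oxygens flank the alkyne and silicon may be delivered to C5, or O-silylation may compete. Fallback, from 15 and back at 18: conjugate hydroiodination of the ynone 15 (LiI, AcOH, MeCN, rt) fixes iodine at C4 by polarity and gives by anti addition the (Z)-β-iodo enone F4. Corey–Bakshi–Shibata reduction ((R)-Me-CBS oxazaborolidine, catecholborane, toluene, −78 °C; the iodoalkenyl group is taken as the large substituent, so this catalyst enantiomer is a prediction to be confirmed) then sets C6 and gives 18.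

3. Step 19. What may go wrong: poor discrimination between the primary hydroxyls and the secondary C6 hydroxyl, leading to over-acylation. Fallback, from 30 and back at 32: the two primary silyl ethers of 30 are cleaved selectively (HF·pyridine buffered with pyridine, THF, 0 °C) to the diol mono-silyl ether F5. Exhaustive acetylation (Ac2O, pyridine, DMAP) gives the diacetate silyl ether F6, and removal of the remaining secondary silyl ether (HF·pyridine, THF, rt) gives 32.

Further compounds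

F1 | step 14 | (4R,5S)-4-[(1S,2Z)-1,4-bis(tert-butyldimethylsilyloxy)-3-iodobut-2-en-1-yl]-5-[(2Z)-2-formyl-5-iodopent-2-en-1-yl]oxolan-2-one | O=C1C[C@@H]([C@H](O[Si](C)(C)C(C)(C)C)/C=C(\I)CO[Si](C)(C)C(C)(C)C)[C@H](C/C(C=O)=C/CCI)O1
F2 | step 14 | (4R,5S)-4-[(1S,2Z)-1,4-bis(tert-butyldimethylsilyloxy)-3-iodobut-2-en-1-yl]-5-[(2Z)-2-(hydroxymethyl)-5-iodopent-2-en-1-yl]oxolan-2-one | O=C1C[C@@H]([C@H](O[Si](C)(C)C(C)(C)C)/C=C(\I)CO[Si](C)(C)C(C)(C)C)[C@H](C/C(CO)=C/CCI)O1
F3 | step 14 | (4R,5S)-4-[(1S,2Z)-1,4-bis(tert-butyldimethylsilyloxy)-3-iodobut-2-en-1-yl]-5-[(2Z)-2-{[(tert-butyldimethylsilyl)oxy]methyl}-5-iodopent-2-en-1-yl]oxolan-2-one | O=C1C[C@@H]([C@H](O[Si](C)(C)C(C)(C)C)/C=C(\I)CO[Si](C)(C)C(C)(C)C)[C@H](C/C(CO[Si](C)(C)C(C)(C)C)=C/CCI)O1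
F4 | step 8 | (4R,5S)-4-[(2Z)-4-(tert-butyldimethylsilyloxy)-3-iodobut-2-enoyl]-5-(1,4-dioxaspiro[4.4]non-6-en-6-ylmethyl)oxolan-2-one | O=C1C[C@@H](C(=O)/C=C(\I)CO[Si](C)(C)C(C)(C)C)[C@H](CC2=CCCC23OCCO3)O1
F5 | step 19 | (3aR,4R,5E,9Z,11aS)-4-(tert-butyldimethylsilyloxy)-6,10-bis(hydroxymethyl)-3-methylidene-3a,4,7,8,11,11a-hexahydrocyclodeca[b]furan-2(3H)-one | C=C1C(=O)O[C@H]2C/C(CO)=C/CC/C(CO)=C\[C@@H](O[Si](C)(C)C(C)(C)C)[C@H]12
F6 | step 19 | [(3aR,4R,5E,9Z,11aS)-4-(tert-butyldimethylsilyloxy)-3-methylidene-2-oxo-2,3,3a,4,7,8,11,11a-octahydrocyclodeca[b]furan-6,10-diyl]bis(methylene) diacetate | C=C1C(=O)O[C@H]2C/C(COC(C)=O)=C/CC/C(COC(C)=O)=C\[C@@H](O[Si](C)(C)C(C)(C)C)[C@H]12
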